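**Plan**

- The chain is numbered C1 (CH2 on the guaiacyl ring) to C7 (CH2 on the 4-hydroxyphenyl ring); the target is the (3S,5S,6S)-triol.
- Enabling feature: the C3 carbinol is 1,3-syn to C5 and lies two carbons from the guaiacyl ring. Its oxygen can therefore come by 1,3-transposition from a benzylic C1 allylic alcohol, while O3 and O5 are held in a 2,4,6-cis-2-phenyl-1,3-dioxane, the only ring made on the way.
- Retrosynthetic cuts, in order: C3–O with the two acetal C–O bonds (key step), C2=C3 (cross-metathesis), C1–C2 (vinyl Grignard on O-benzylvanillin), then C3–C4 and C7–aryl (two cuprate openings of a C4 diepoxide).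
- Forward: aryl cuprate, O-benzylation and vinyl cuprate elaborate (S,S)-diepoxybutane at its two CH2 termini; metathesis joins the racemic aryl vinyl carbinol; Re2O7 transposition closes the dioxane; diimide reduction and hydrogenolysis finish.
- Stereochemistry: C5 and C6 are the two L-threitol (L-tartrate) centres and no bond to them is ever broken; C3 is set syn to C5 under thermodynamic control in the chair acetal.

Key step: step 8

Assumption: compound 1, the ditosylate of 2,3-O-isopropylidene-L-threitol (L-tartrate series), is a catalogue chemical and is taken as the chiral starting material; it already holds both purchased stereocentres.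

**Route**

Step 1
Reactants: 1 (−)-1,4-di-O-tosyl-2,3-O-isopropylidene-L-threitol
Product: 2 1,4-di-O-tosyl-L-threitol
Conditions: MsOH (cat.), 95% EtOH, reflux
Reagents that add atoms: none
Why: Acid-catalysed acetal hydrolysis should free the trans-diol while the primary sulfonates and both stereocentres stay untouched.

Step 2
Reactants: 2 1,4-di-O-tosyl-L-threitol
Product: 3 (S,S)-1,2:3,4-diepoxybutane
Conditions: KOH, H2O/Et2O, rt
Reagents that add atoms: none
Why: Double intramolecular Williamson closure (3-exo-tet), each alkoxide displacing the neighbouring primary tosylate, so no bond to either stereocentre is broken and the C2-symmetric diepoxide should result.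

Step 3
Reactants: 3 (S,S)-1,2:3,4-diepoxybutane, 4 1-(benzyloxy)-4-bromobenzene
Product: 6 (1S)-2-[4-(benzyloxy)phenyl]-1-[(2S)-oxiran-2-yl]ethan-1-ol, via 4-benzyloxyphenylmagnesium bromide 5 (not isolated)
Conditions: Mg, THF, rt; then slow addition to 3 (3 equiv), CuI (10 mol%), THF, −40 → −20 °C; H2O quench; excess 3 recovered by distillation
Reagents that add atoms: none
Why: Copper-catalysed Grignard opening of a terminal epoxide is an SN2 attack at the CH2 terminus, so the carbinol centre (future C6) keeps its configuration; the C2 symmetry makes both epoxides equivalent and the excess of 3 limits double opening.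

Step 4
Reactants: 6 (1S)-2-[4-(benzyloxy)phenyl]-1-[(2S)-oxiran-2-yl]ethan-1-ol
Product: 7 (2S)-2-[(1S)-1-(benzyloxy)-2-[4-(benzyloxy)phenyl]ethyl]oxirane
Conditions: NaH, BnBr, n-Bu4NI (cat.), THF, 0 °C → rt (NaH added last)
Reagents that add atoms: benzyl bromide, BrCc1ccccc1
Why: Williamson etherification of the secondary alkoxide, which is trapped as it forms at low temperature so that epoxide migration should not compete; it installs the O6 cap needed in step 8.

Step 5
Reactants: 7 (2S)-2-[(1S)-1-(benzyloxy)-2-[4-(benzyloxy)phenyl]ethyl]oxirane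
Product: 8 (2S,3S)-2-(benzyloxy)-1-[4-(benzyloxy)phenyl]hex-5-en-3-ol
Conditions: vinylmagnesium bromide, CuI (10 mol%), THF, −40 → −20 °C; H2O quench
Reagents that add atoms: vinylmagnesium bromide, C=C[Mg]Br
Why: Copper-catalysed vinyl Grignard opening at the epoxide CH2 forms the C3–C4 bond and should give the homoallylic alcohol with the C5 carbinol configuration carried over unchanged.

Step 6
Reactants: 9 4-(benzyloxy)-3-methoxybenzaldehyde
Product: 10 rac-1-[4-(benzyloxy)-3-methoxyphenyl]prop-2-en-1-ol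
Conditions: vinylmagnesium bromide, THF, 0 °C; H2O quench
Reagents that add atoms: vinylmagnesium bromide, C=C[Mg]Br
Why: Grignard 1,2-addition to an aryl aldehyde; the racemate suffices because the C1 configuration is erased in step 8.

Step 7
Reactants: 8 (2S,3S)-2-(benzyloxy)-1-[4-(benzyloxy)phenyl]hex-5-en-3-ol, 10 rac-1-[4-(benzyloxy)-3-methoxyphenyl]prop-2-en-1-ol
Product: 11 (2E,5S,6S)-6-(benzyloxy)-1-[4-(benzyloxy)-3-methoxyphenyl]-7-[4-(benzyloxy)phenyl]hept-2-ene-1,5-diol (C1 epimers)
Conditions: Hoveyda–Grubbs II (5 mol%), 10 (3 equiv), 1,4-benzoquinone (10 mol%), CH2Cl2, 40 °C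
Reagents that add atoms: none
Why: Olefin cross-metathesis of a terminal homoallylic alkene with a slowly dimerising secondary allylic alcohol used in excess should give mainly the E-alkene; neither the alkene geometry nor the C1 configuration matters for the next step.

Step 8
Reactants: 11 (2E,5S,6S)-6-(benzyloxy)-1-[4-(benzyloxy)-3-methoxyphenyl]-7-[4-(benzyloxy)phenyl]hept-2-ene-1,5-diol (C1 epimers), 12 benzaldehyde dimethyl acetal
Product: 14 (2S,4S,6R)-4-[(1S)-1-(benzyloxy)-2-[4-(benzyloxy)phenyl]ethyl]-6-[(E)-2-[4-(benzyloxy)-3-methoxyphenyl]ethenyl]-2-phenyl-1,3-dioxane (2,4,6-cis), via transposed allylic diol 13 (not isolated)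
Conditions: Re2O7 (5 mol%), 12 (2.5 equiv), CH2Cl2, 0 °C → rt; Et3N quench
Reagents that add atoms: none
Why: Re2O7 turns the benzylic C1 hydroxyl into a perrhenate ester that passes oxygen to C3 by a reversible [3,3] shift (or by ion-pair collapse, given the electron-rich aryl group), and the transposed diol 13 is drained from the equilibrium by acetal exchange with 12. The closest known reaction type is the Re2O7-catalysed 1,3-transposition of 2-ene-1,5-diols with in situ capture as 1,3-syn benzylidene acetals; here conjugation of the new E-alkene with the aryl ring adds to the driving force. The 1,3-dioxane closes by 6-endo-trig addition of the C3 hydroxyl to the oxocarbenium ion carried on O5, that is, by ordinary acetalisation. C3 is set under thermodynamic control by the fixed C5 centre, because only the 4,6-cis isomer places both ring substituents equatorial in the chair, and the acetal carbon follows by placing phenyl equatorial, which gives the 2,4,6-cis ring. The step needs oxygen delivery to C3 instead of return to C1 and capture by O5 in a six-membered acetal instead of other cyclisations; reversibility of every C–O bond-forming event, styrene conjugation and the benzyl cap on O6 (no dioxolane, no tetrahydrofuran) should secure this. Since the C1 epimers and any Z-isomer of 11 converge on one product, the mixture from step 7 is used as such.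

Step 9
Reactants: 14 (2S,4S,6R)-4-[(1S)-1-(benzyloxy)-2-[4-(benzyloxy)phenyl]ethyl]-6-[(E)-2-[4-(benzyloxy)-3-methoxyphenyl]ethenyl]-2-phenyl-1,3-dioxane
Product: 15 (2S,4S,6S)-4-[(1S)-1-(benzyloxy)-2-[4-(benzyloxy)phenyl]ethyl]-6-[2-[4-(benzyloxy)-3-methoxyphenyl]ethyl]-2-phenyl-1,3-dioxane
Conditions: TsNHNH2 (excess), NaOAc, DME/H2O, reflux
Reagents that add atoms: none
Why: Diimide reduction transfers two hydrogens to the C=C bond in a concerted syn fashion and cannot cleave C–O bonds, so the alkene should be saturated before the allylic C3–O bond is exposed to palladium; the descriptor change at the ring carbon is a CIP effect only.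

Step 10
Reactants: 15 (2S,4S,6S)-4-[(1S)-1-(benzyloxy)-2-[4-(benzyloxy)phenyl]ethyl]-6-[2-[4-(benzyloxy)-3-methoxyphenyl]ethyl]-2-phenyl-1,3-dioxane
Product: 16 (2S,3S,5S)-7-(4-hydroxy-3-methoxyphenyl)-1-(4-hydroxyphenyl)heptane-2,3,5-triol
Conditions: H2 (1 atm), Pd(OH)2/C, EtOAc/MeOH, rt
Reagents that add atoms: none
Why: Catalytic hydrogenolysis should cleave the three benzyl ethers and the benzylidene acetal in one operation, while the C3–O, C5–O and C6–O bonds, none of them benzylic or allylic any longer, stay intact.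

**Compound list**

1 | [(4S,5S)-2,2-dimethyl-1,3-dioxolane-4,5-diyl]bis(methylene) bis(4-methylbenzenesulfonate) [(−)-1,4-di-O-tosyl-2,3-O-isopropylidene-L-threitol] | CC1(C)O[C@@H](COS(=O)(=O)c2ccc(C)cc2)[C@H](COS(=O)(=O)c2ccc(C)cc2)O1 | starting material
2 | (2S,3S)-2,3-dihydroxybutane-1,4-diyl bis(4-methylbenzenesulfonate) (1,4-di-O-tosyl-L-threitol) | Cc1ccc(cc1)S(=O)(=O)OC[C@H](O)[C@@H](O)COS(=O)(=O)c1ccc(C)cc1 | intermediate
3 | (2S,2'S)-2,2'-bioxirane [(S,S)-1,2:3,4-diepoxybutane] | C1O[C@@H]1[C@@H]1CO1 | intermediate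
4 | 1-(benzyloxy)-4-bromobenzene | Brc1ccc(OCc2ccccc2)cc1 | starting material
5 | [4-(benzyloxy)phenyl]magnesium bromide | Br[Mg]c1ccc(OCc2ccccc2)cc1 | intermediate (not isolated)
6 | (1S)-2-[4-(benzyloxy)phenyl]-1-[(2S)-oxiran-2-yl]ethan-1-ol | O[C@@H](Cc1ccc(OCc2ccccc2)cc1)[C@@H]1CO1 | intermediate
7 | (2S)-2-[(1S)-1-(benzyloxy)-2-[4-(benzyloxy)phenyl]ethyl]oxirane | c1ccccc1CO[C@@H](Cc1ccc(OCc2ccccc2)cc1)[C@@H]1CO1 | intermediate
8 | (2S,3S)-2-(benzyloxy)-1-[4-(benzyloxy)phenyl]hex-5-en-3-ol | C=CC[C@H](O)[C@@H](OCc1ccccc1)Cc1ccc(OCc2ccccc2)cc1 | intermediate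
9 | 4-(benzyloxy)-3-methoxybenzaldehyde | COc1cc(C=O)ccc1OCc1ccccc1 | starting material
10 | rac-1-[4-(benzyloxy)-3-methoxyphenyl]prop-2-en-1-ol | COc1cc(C(O)C=C)ccc1OCc1ccccc1 | intermediate
11 | (2E,5S,6S)-6-(benzyloxy)-1-[4-(benzyloxy)-3-methoxyphenyl]-7-[4-(benzyloxy)phenyl]hept-2-ene-1,5-diol (C1 epimers) | COc1cc(C(O)/C=C/C[C@H](O)[C@@H](OCc2ccccc2)Cc2ccc(OCc3ccccc3)cc2)ccc1OCc1ccccc1 | intermediate
12 | benzaldehyde dimethyl acetal [(dimethoxymethyl)benzene] | COC(OC)c1ccccc1 | starting material
13 | (1E,5S,6S)-6-(benzyloxy)-1-[4-(benzyloxy)-3-methoxyphenyl]-7-[4-(benzyloxy)phenyl]hept-1-ene-3,5-diol (C3 epimers) | COc1cc(/C=C/C(O)C[C@H](O)[C@@H](OCc2ccccc2)Cc2ccc(OCc3ccccc3)cc2)ccc1OCc1ccccc1 | intermediate (not isolated)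
14 | (2S,4S,6R)-4-[(1S)-1-(benzyloxy)-2-[4-(benzyloxy)phenyl]ethyl]-6-[(E)-2-[4-(benzyloxy)-3-methoxyphenyl]ethenyl]-2-phenyl-1,3-dioxane (2,4,6-cis) | COc1cc(/C=C/[C@H]2C[C@@H]([C@@H](OCc3ccccc3)Cc3ccc(OCc4ccccc4)cc3)O[C@@H](c3ccccc3)O2)ccc1OCc1ccccc1 | intermediate
15 | (2S,4S,6S)-4-[(1S)-1-(benzyloxy)-2-[4-(benzyloxy)phenyl]ethyl]-6-[2-[4-(benzyloxy)-3-methoxyphenyl]ethyl]-2-phenyl-1,3-dioxane (2,4,6-cis) | COc1cc(CC[C@H]2C[C@@H]([C@@H](OCc3ccccc3)Cc3ccc(OCc4ccccc4)cc3)O[C@@H](c3ccccc3)O2)ccc1OCc1ccccc1 | intermediate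
16 | (2S,3S,5S)-7-(4-hydroxy-3-methoxyphenyl)-1-(4-hydroxyphenyl)heptane-2,3,5-triol | COc1cc(CC[C@H](O)C[C@H](O)[C@@H](O)Cc2ccc(O)cc2)ccc1O | target

**Step count**

Total: 10 steps. Longest linear sequence: 9 steps (steps 1–5 and 7–10); step 6 is a one-step side branch.

**Steps most likely to fail**

Step 8 (key step). The electron-rich benzylic allylic system may ionise faster than the acetal captures it. That would open the way to Friedel–Crafts oligomerisation, cyclisation of O5 onto C1 to a dihydropyran, elimination to a diene, or stalling at methyl ethers and mixed acetals. The fallback sets out from 11 and sets C3–O by conjugate addition instead of transposition. MnO2 in CH2Cl2 should oxidise only the allylic, benzylic C1 hydroxyl to give (2E,5S,6S)-6-(benzyloxy)-1-[4-(benzyloxy)-3-methoxyphenyl]-7-[4-(benzyloxy)phenyl]-5-hydroxyhept-2-en-1-one F1. Benzaldehyde with catalytic KOtBu in THF at 0 °C then adds the hemiacetal alkoxide of O5 to the enone (oxa-Michael addition under thermodynamic control), which should give the 2,4,6-cis keto acetal 1-[4-(benzyloxy)-3-methoxyphenyl]-2-[(2S,4R,6S)-6-[(1S)-1-(benzyloxy)-2-[4-(benzyloxy)phenyl]ethyl]-2-phenyl-1,3-dioxan-4-yl]ethan-1-one F2. NaBH4 in MeOH reduces the ketone to the benzylic alcohol 1-[4-(benzyloxy)-3-methoxyphenyl]-2-[2,4,6-cis-6-[(1S)-1-(benzyloxy)-2-[4-(benzyloxy)phenyl]ethyl]-2-phenyl-1,3-dioxan-4-yl]ethan-1-ol F3 (carbinol epimers, ring centres as in F2). Hydrogenolysis over Pd/C in ethanol with a trace of HCl should then remove the benzylic hydroxyl together with the acetal and the benzyl ethers, and the sequence comes back to the route at 16.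

Step 7. Ruthenium hydride species may isomerise the aryl vinyl carbinol to the aryl ethyl ketone, and self-metathesis or slow turnover in the presence of two free hydroxyls may starve the cross-coupling. The fallback sets out from 7 and builds C1–C2 by acetylide addition instead of metathesis. Lithium acetylide–ethylenediamine in DMSO should open the epoxide at CH2 to give (2S,3S)-2-(benzyloxy)-1-[4-(benzyloxy)phenyl]hex-5-yn-3-ol F4. Its dianion (n-BuLi, 2 equiv, THF, −78 °C) adds to aldehyde 9 to give (5S,6S)-6-(benzyloxy)-1-[4-(benzyloxy)-3-methoxyphenyl]-7-[4-(benzyloxy)phenyl]hept-2-yne-1,5-diol F5 (C1 epimers). Red-Al in THF reduces the propargylic alcohol by trans-hydroalumination to the E-alkene, and the sequence comes back to the route at 11.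

Step 3. The remaining epoxide of the mono-adduct may be opened a second time, and magnesium halide may open the epoxide to a bromohydrin, so the material balance of the mono-opening may be poor. The fallback sets out from 4 (as its Grignard reagent 5) and swaps the C2-symmetric diepoxide for a one-epoxide chiral building block plus a substrate-controlled allylation. Copper-catalysed opening of purchased methyl (2S)-oxirane-2-carboxylate (COC(=O)[C@@H]1CO1) at CH2 should give methyl (2S)-3-[4-(benzyloxy)phenyl]-2-hydroxypropanoate F6. Benzylation with BnBr and Ag2O gives methyl (2S)-2-(benzyloxy)-3-[4-(benzyloxy)phenyl]propanoate F7. DIBAL-H at −78 °C gives (2S)-2-(benzyloxy)-3-[4-(benzyloxy)phenyl]propanal F8, which is used without purification. Chelation-controlled allylation (allyltributylstannane, MgBr2·OEt2, CH2Cl2, −78 °C) should deliver the syn product, and the sequence comes back to the route at 8.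

**Further compounds**

F1 | step 8 | (2E,5S,6S)-6-(benzyloxy)-1-[4-(benzyloxy)-3-methoxyphenyl]-7-[4-(benzyloxy)phenyl]-5-hydroxyhept-2-en-1-one | COc1cc(C(=O)/C=C/C[C@H](O)[C@@H](OCc2ccccc2)Cc2ccc(OCc3ccccc3)cc2)ccc1OCc1ccccc1
F2 | step 8 | 1-[4-(benzyloxy)-3-methoxyphenyl]-2-[(2S,4R,6S)-6-[(1S)-1-(benzyloxy)-2-[4-(benzyloxy)phenyl]ethyl]-2-phenyl-1,3-dioxan-4-yl]ethan-1-one | COc1cc(C(=O)C[C@H]2C[C@@H]([C@@H](OCc3ccccc3)Cc3ccc(OCc4ccccc4)cc3)O[C@@H](c3ccccc3)O2)ccc1OCc1ccccc1
F3 | step 8 | 1-[4-(benzyloxy)-3-methoxyphenyl]-2-[2,4,6-cis-6-[(1S)-1-(benzyloxy)-2-[4-(benzyloxy)phenyl]ethyl]-2-phenyl-1,3-dioxan-4-yl]ethan-1-ol (carbinol epimers) | COc1cc(C(O)C[C@H]2C[C@@H]([C@@H](OCc3ccccc3)Cc3ccc(OCc4ccccc4)cc3)O[C@@H](c3ccccc3)O2)ccc1OCc1ccccc1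
F4 | step 7 | (2S,3S)-2-(benzyloxy)-1-[4-(benzyloxy)phenyl]hex-5-yn-3-ol | C#CC[C@H](O)[C@@H](OCc1ccccc1)Cc1ccc(OCc2ccccc2)cc1
F5 | step 7 | (5S,6S)-6-(benzyloxy)-1-[4-(benzyloxy)-3-methoxyphenyl]-7-[4-(benzyloxy)phenyl]hept-2-yne-1,5-diol (C1 epimers) | COc1cc(C(O)C#CC[C@H](O)[C@@H](OCc2ccccc2)Cc2ccc(OCc3ccccc3)cc2)ccc1OCc1ccccc1
F6 | step 3 | methyl (2S)-3-[4-(benzyloxy)phenyl]-2-hydroxypropanoate | COC(=O)[C@@H](O)Cc1ccc(OCc2ccccc2)cc1
F7 | step 3 | methyl (2S)-2-(benzyloxy)-3-[4-(benzyloxy)phenyl]propanoate | COC(=O)[C@@H](OCc1ccccc1)Cc1ccc(OCc2ccccc2)cc1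
F8 | step 3 | (2S)-2-(benzyloxy)-3-[4-(benzyloxy)phenyl]propanal | O=C[C@@H](OCc1ccccc1)Cc1ccc(OCc2ccccc2)cc1
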